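If a substrate that ends as tetra adduct has taken 4 partners, a flask's partner charge can be held against one number.

| flask | substrate | partner | remark | time |
|---|---|---|---|---|
| alpha | 0.024 M | 1.4 equiv | run made earlier |  |
| eta | 0.024 M | 5.7 equiv | run made earlier |  |
| grey | 0.024 M | 1.20 equiv |  | 2.0 d |
| violet | 0.024 M | 3.00 equiv |  | 2.0 d |
| blue | 0.024 M | 4.00 equiv |  | 2.0 d |

- alpha (time / h: tetra adduct / %, single product / %, substrate / %): 2.50: 7, 36, 0; 4.00: 8, 34, 0; 6.00: 7, 35, 0; 10.0: 8, 33, 0; 15.0: 4, 34, 1; 20.0: 8, 33, 0; 30.0: 6, 31, 2
- eta (time / h: tetra adduct / %, single product / %, substrate / %): 2.50: 92, 1, 0; 4.00: 94, 2, 0; 6.00: 94, 0, 0; 10.0: 92, 0, 0; 15.0: 92, 2, 1; 20.0: 92, 0, 0; 30.0: 92, 1, 0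

(scatter of a reading: 1.5 percentage points)

* tetra adduct at the end, in percent of the substrate charged, for each flask in turn (grey, violet, blue)



We follow one substrate in slow motion. First it is consumed, how early we cannot read: the eta run already shows 0 % substrate at its first reading, 2.50 h. In the middle it takes up partner stepwise, as we read the alpha run: at 1.4 equiv, the first reading shows 36 % single product, 7 % tetra adduct and 57.0 % unseen, which we take for partial adducts and losses. At the end the eta tetra adduct stays flat within the scatter, averaging 92.6 %, so we read that average as a substrate's chance of getting through with partner in excess, and treat the 2-day flasks as finished.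

Hence the partner demand, 4 times that chance, the equivalents a flask puts into tetra adduct when the eta share of its substrate gets through: 3.70 equiv.

Our reckoning is this. Blue, at 4.00 equiv, is charged above the demand, so we expect tetra adduct near 92.6 % and 7.43 % of its partner left. Violet, at 3.00 equiv, is charged below it, so its tetra adduct stays under 75.0 %, the value if all its partner reached tetra adduct. Grey has less partner than alpha and should read below the 7 % of alpha's first reading.

The forecast gives 5 %, 50 % and 85 %, holding for blue that “the charge is just stoichiometric”; its blue value lies below ours.

    substrate + partner → single product + released group (k = 18.6 /M/min)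
    partner + single product → bis adduct + released group (k = 8.63 /M/min)
    partner + bis adduct → triple product + released group (k = 19.5 /M/min)
    partner + triple product → tetra adduct + released group (k = 8.97 /M/min)
    substrate + released group → side product A (k = 7.91 /M/min)
    substrate + single product → side product B (k = 1.47 /M/min)

The flasks end at 3.90 % (grey), 56.6 % (violet) and 89.9 % (blue). In grey, at 6.82 × 10⁻⁴ d, substrate had a half-life of 0.032 h by its step with partner, and released group was being made 6.85 times faster than used up; side product A stands at 27.5 % at the end. Blue, where substrate ran out first and 0 % of it is left, keeps 9.9 % of its partner against our 7.43 %. Violet, 0.703 equiv short of the demand, has partner as limiting reagent for tetra adduct, with 0 % left and triple product at 19.1 %.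

The runs are simulated for an exercise, noise included.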